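## The problem

Eduesmine is a single tetrahydrofuran ring (O1, C2–C5) that carries two identical 4-hydroxy-3-methoxyphenyl groups at C2 and C5 and two hydroxymethyl arms, C3a on C3 and C4a on C4. All four ring carbons are stereocentres of S configuration, and a twofold axis passes through O1 and the midpoint of C3–C4. The relative arrangement is cis (C2 aryl/C3 arm), trans (C3 arm/C4 arm), cis (C4 arm/C5 aryl), so each aryl group has a neighbour on its own face, which is the less stable arrangement at both benzylic carbons. These benzylic ether carbons are also the fragile part: with a para oxygen donor the ring C–O bond ionises under acid and recloses to the trans isomer, and the same bonds are open to hydrogenolysis, so both cis relationships must be set kinetically and then kept away from acid and from H2 over Pd/C. Absolute configuration has to enter with the first C–C bond, because there is no stereocentre outside the ring to borrow from. After that, C2 and C3 can direct C4 (attack on a ring enolate anti to the C3 arm), and C3 and C4 can direct C5 (addition to a ring oxocarbenium ion). The feature that opens the molecule is that O1–C2 with its aryl group is a masked aryl aldehyde, while C3–C4–C5, with C5 at the acid oxidation level, is the homoenolate of an enal whose β-carbon (C3) already carries C3a. Joining C3 to C2 and letting O1 acylate C5 gives a cis-β,γ-disubstituted γ-lactone that holds C2 and C3 in the required sense.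

## Retrosynthesis

**Protecting groups.** Target 19 is traced back to the fully protected tetrahydrofuran 17 by cleaving three O–Si bonds and one O–S bond, passing through monotosylate 18. Fluoride and hydroxide are used because acid would epimerise C2 and C5 and H2 over Pd/C could open the ring; benzyl ethers are therefore avoided throughout. Compound 17 has the full skeleton and all four stereocentres, so nothing but deprotection is asked of the last step.

**C5–aryl bond.** Compound 17 is cut at C5–aryl into the 2-benzenesulfonyl ether 12 (an oxocarbenium precursor with hydrogen already on C5) and arylzinc bromide 16. The neighbouring option, adding the aryl group to the lactone carbonyl and then reducing the hemiketal with a silane, is set aside. In the envelope of the ring cation (C3 as flap, both arms pseudoequatorial) nucleophiles prefer the inside face, which is the face of the C4 arm. A hydride entering there would leave the aryl group trans to the C4 arm; an aryl nucleophile entering there gives the required cis C4 arm/C5 aryl and trans C2/C5 diaryl arrangement. Closing O1–C5 by substitution at an electron-rich benzylic carbinol is also rejected, because it tends toward ionisation and the trans isomer. The forward reaction must be selective for the inside face and must not ionise C2–O1; the sulfonyloxy group on the C2 aryl lowers that risk.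

**C5 oxidation level.** Sulfone 12 comes from lactol 11 by sulfinate exchange, and 11 from lactone 10 by partial reduction. No skeletal bond is cut; the forward steps must leave the silyl ethers and the aryl sulfonate intact.

**C4–C4a bond.** Lactone 10 is the silyl ether of hydroxymethyl lactone 9, which is cut at C4–C4a into a one-carbon electrophile at the aldehyde oxidation level and lithium enolate 8 of lactone 7. Placing C4a in the enal instead would require an α-branched enal, a poor homoenolate precursor. An alkoxymethyl halide would bring in a benzyl ether that needs hydrogenolysis. In 7 the C3 arm and the C2 aryl share one face, so the electrophile should enter from the other and give the C3/C4 trans relationship.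

**Key disconnection.** Lactone 7 is cut at C2–C3 and O1–C5 into aldehyde 2 and enal 6. Against an aldol-type cut at C3–C4 or an etherification at O1–C2, this one forms the ring, both stereocentres and the absolute configuration in one catalytic step from a vanillin-derived aldehyde, and it is a pure addition in which no atom of either partner is lost. The forward annulation must be cross-selective, cis-selective and enantioselective. Two choices serve this: the phenol of the aldehyde is a tosylate, which makes 2 electron-poor like the halobenzaldehydes that are the standard partners, and the γ-oxygen of 6 is a silyl ether, a poor leaving group.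

**Starting materials.** Enal 6 comes from the Z-enal 5 by isomerisation, 5 from allylic alcohol 4 by oxidation, and 4 from (Z)-but-2-ene-1,4-diol 3 by monosilylation. Aldehyde 2 is the tosylate of vanillin 1. Arylzinc 16 comes via Grignard reagent 15 from bromide 14, the silyl ether of 4-bromo-2-methoxyphenol 13.

## Roads not taken

**Alternative 1:** The cut is at C4–C5 and C2–C3 without ring formation. 5-(d-Menthyloxy)furan-2(5H)-one A1 would take up the lithio derivative of 2-[4-(benzyloxy)-3-methoxyphenyl]-1,3-dithiane A2 at its β-carbon, and the lactone enolate would be trapped by 4-(benzyloxy)-3-methoxybenzaldehyde A3 to give the all-trans adduct A4.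
- Merits: absolute configuration comes from a crystalline acetal auxiliary with dependable anti addition, and A4 holds every carbon of the target after one flask. In certainty of absolute configuration this road is better than the chosen plan, whose enantiomeric purity rests on a catalyst.
- Weak points: in A4, C5 is a dithioketal with no configuration and C2 is a free benzylic carbinol. The route then needs dithiane removal next to electron-rich arenes, ketone reduction, reduction of the lactone and acetal to the two arms, differentiation of the hydroxyls and an etherification at an electron-rich benzylic carbon. That last step tends toward ionisation and the trans isomers, whereas the target is cis at both ends.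
- Comparison: the chosen plan fixes C2 inside a ring during C–C bond formation and sets C5 by kinetic addition, in fewer steps after the key step.

**Alternative 2:** The cut is at both C–aryl bonds. trans-N,N'-Di(quinolin-8-yl)tetrahydrofuran-3,4-dicarboxamide A5 would be arylated twice with 1-(benzyloxy)-4-iodo-2-methoxybenzene A6 under Pd(OAc)2 and AgOAc (divalent palladium) to give A7.
- Merits: this road uses the twofold symmetry, installs both aryl groups in one operation, and the palladacycle geometry places each aryl cis to its amide, which is the relationship the target needs at both ends. On paper it is shorter and more convergent than the chosen plan.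
- Weak points: the second arylation on an already crowded ring; the need for A5 as a single enantiomer (resolution or auxiliary); stoichiometric silver; and removal and reduction of two hindered aminoquinoline amides on a scaffold whose C3 and C4 are α to carbonyl groups and strained by cis aryl groups.
- Comparison: the chosen plan sets against the shorter route a catalytic source of absolute configuration and an endgame of simple deprotections with no epimerisable carbonyl stage after both aryl groups are in place.

**Alternative 3:** The cut is at O1–C2, C2–C3 and C4–C5. Rh2(OAc)4 would convert 1-(benzyloxy)-4-(diazomethyl)-2-methoxybenzene A8 into a carbene that forms a carbonyl ylide with aldehyde A3; cycloaddition to dimethyl fumarate A9 gives A10.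
- Merits: ring, three bonds and four stereocentres form in one step from simple pieces, with the C3/C4 trans relationship inherited from the fumarate. No plan, the chosen one included, matches this convergence.
- Weak points: A10 is racemic unless a catalyst controls a free ylide, and both aryl groups are trans to their neighbouring esters. The target would need two contra-thermodynamic benzylic inversions, for which ionisation chemistry only leads further toward trans. Dioxolane and epoxide formation compete.
- Comparison: the chosen plan is longer but reaches the cis,trans,cis array by kinetic steps.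

Key step: step 4

Assumption 1: "eduesmine" is taken to be the (2S,3S,4S,5S) compound of the structure given, with both aryl groups cis to their neighbouring hydroxymethyl arms.
Assumption 2: the sense of induction of the aminoindanol-derived N-mesityl triazolium carbene with this enal/aldehyde pair cannot be predicted with confidence. The route is written for the antipode of the precatalyst, (5aS,10bR)- or (5aR,10bS)-2-mesityl-5a,10b-dihydro-4H,6H-indeno[2,1-b][1,2,4]triazolo[4,3-d][1,4]oxazin-2-ium chloride, that gives the (4S,5S) lactone 7.

## Route

Step 1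
Reactants: 1 vanillin (4-hydroxy-3-methoxybenzaldehyde)
Product: 2 3-methoxy-4-(tosyloxy)benzaldehyde
Conditions: TsCl, Et3N, DMAP (cat.), CH2Cl2, 0 °C to rt
Reagents that add atoms: p-toluenesulfonyl chloride, SMILES Cc1ccc(cc1)S(=O)(=O)Cl
Why: O-sulfonylation of the only nucleophilic site, the phenol; the tosylate turns the para substituent of the aldehyde from a donor into an acceptor for step 4 and later shields C2–O1 from ionisation.

Step 2
Reactants: 3 (Z)-but-2-ene-1,4-diol
Product: 4 (Z)-4-(tert-butyldiphenylsilyloxy)but-2-en-1-ol
Conditions: NaH (1.0 equiv), THF, 0 °C to rt; TBDPSCl (1.0 equiv), rt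
Reagents that add atoms: tert-butyldiphenylsilyl chloride, SMILES CC(C)(C)[Si](Cl)(c1ccccc1)c1ccccc1
Why: Monosilylation of a symmetric diol through its monosodium alkoxide, a standard desymmetrisation by stoichiometry.

Step 3
Reactants: 4 (Z)-4-(tert-butyldiphenylsilyloxy)but-2-en-1-ol
Product: 6 (E)-4-(tert-butyldiphenylsilyloxy)but-2-enal, via Z-enal 5 (not isolated)
Conditions: C5H5NH[CrO3Cl] (pyridinium chlorochromate, 1.5 equiv), Celite, CH2Cl2, rt
Reagents that add atoms: none
Why: Chromate-ester oxidation of the allylic alcohol by hexavalent chromium gives the Z-enal, which isomerises under the mildly acidic pyridinium conditions to the conjugated, more stable E-enal.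

Step 4
Reactants: 2 3-methoxy-4-(tosyloxy)benzaldehyde; 6 (E)-4-(tert-butyldiphenylsilyloxy)but-2-enal
Product: 7 (4S,5S)-4-[(tert-butyldiphenylsilyloxy)methyl]-5-[3-methoxy-4-(tosyloxy)phenyl]dihydrofuran-2(3H)-one (4,5-cis lactone)
Conditions: chiral aminoindanol-derived N-mesityl triazolium chloride (10 mol %), DBU (8 mol %), THF, rt; aldehyde in twofold excess, enal added by syringe pump
Reagents that add atoms: none
Why: The carbene adds to C1 of enal 6 and proton transfer gives the extended enaminol (homoenolate equivalent), whose β-carbon attacks the carbonyl carbon of aldehyde 2 to form the C4–C5 bond of the lactone (C3–C2 of the target); tautomerisation then gives an acyl azolium. The benzylic alkoxide closes the ring by 5-exo-trig O-acylation at the acyl azolium carbon (O1–C5 of the target) and releases the carbene. The closest known reaction type is the N-heterocyclic carbene-catalysed homoenolate annulation of enals with aryl aldehydes to cis-γ-butyrolactones. Both stereocentres arise in the C–C bond-forming event: the indane wall of the catalyst shields one face of the E-configured extended enol and so fixes C4, and the aldehyde approaches with its aryl group turned away from the azolium, which places the aryl cis to the silyloxymethyl group and fixes C5. The step needs homoenolate reactivity in place of acyl-anion reactivity, which the N-mesityl triazolium favours. It needs cross-annulation in place of enal self-annulation, which the electron-poor sulfonyloxy aldehyde in excess and the slow addition of 6 should secure. It also needs C–C bond formation to outrun vinylogous loss of the γ-oxygen, for which the silyl ether was chosen as a poor leaving group. The equation is a one-to-one addition in which every atom of 2 and of 6 ends up in 7, so the surplus aldehyde is simply unreacted material to be separated.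

Step 5
Reactants: 7 (4S,5S)-4-[(tert-butyldiphenylsilyloxy)methyl]-5-[3-methoxy-4-(tosyloxy)phenyl]dihydrofuran-2(3H)-one
Product: 9 (3S,4S,5S)-3-(hydroxymethyl)-4-[(tert-butyldiphenylsilyloxy)methyl]-5-[3-methoxy-4-(tosyloxy)phenyl]dihydrofuran-2(3H)-one (3,4-trans 4,5-cis), via lithium enolate 8 (not isolated)
Conditions: LiN(SiMe3)2 (1.1 equiv), THF, −78 °C; HCHO gas (from cracked paraformaldehyde), −78 to −40 °C; aq. NH4Cl
Reagents that add atoms: formaldehyde, SMILES C=O
Why: Aldol hydroxymethylation of a lactone enolate; the C4 arm and the C5 aryl group occupy one face of the enolate, so formaldehyde should enter from the other and set C3 trans to the C4 arm, which is also the thermodynamically preferred arrangement should the product re-enolise.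

Step 6
Reactants: 9 hydroxymethyl lactone
Product: 10 (3S,4S,5S)-3-[(tert-butyldimethylsilyloxy)methyl]-4-[(tert-butyldiphenylsilyloxy)methyl]-5-[3-methoxy-4-(tosyloxy)phenyl]dihydrofuran-2(3H)-one
Conditions: TBSCl, imidazole, DMF, 0 °C to rt
Reagents that add atoms: tert-butyldimethylsilyl chloride, SMILES CC(C)(C)[Si](C)(C)Cl
Why: Standard silylation of a primary alcohol under near-neutral conditions, which avoids dehydration of the β-hydroxy lactone and gives an arm removable by fluoride.

Step 7
Reactants: 10 bis-silylated lactone
Product: 11 (3S,4S,5S)-3-[(tert-butyldimethylsilyloxy)methyl]-4-[(tert-butyldiphenylsilyloxy)methyl]-5-[3-methoxy-4-(tosyloxy)phenyl]tetrahydrofuran-2-ol (both C2 epimers)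
Conditions: i-Bu2AlH (1.2 equiv), CH2Cl2, −78 °C; aq. KNaC4H4O6 (potassium sodium tartrate)
Reagents that add atoms: none
Why: Partial reduction of a lactone to the lactol through the tetrahedral aluminate, which is stable at −78 °C; aryl sulfonate and silyl ethers are inert at this temperature.

Step 8
Reactants: 11 lactol
Product: 12 (3S,4S,5S)-2-(benzenesulfonyl)-3-[(tert-butyldimethylsilyloxy)methyl]-4-[(tert-butyldiphenylsilyloxy)methyl]-5-[3-methoxy-4-(tosyloxy)phenyl]tetrahydrofuran (both C2 epimers)
Conditions: PhSO2H (3 equiv), CaCl2 (powder), CH2Cl2, rt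
Reagents that add atoms: benzenesulfinic acid, SMILES OS(=O)c1ccccc1
Why: Acid-promoted exchange of the anomeric hydroxyl for sulfinate sulfur through the ring oxocarbenium ion, with CaCl2 taking up the water; this is the established route to 2-benzenesulfonyl cyclic ethers, and the electron-poor aryl group at the other benzylic carbon should keep that centre from ionising.

Step 9
Reactants: 13 4-bromo-2-methoxyphenol
Product: 14 (4-bromo-2-methoxyphenoxy)(tert-butyl)dimethylsilane
Conditions: TBSCl, imidazole, CH2Cl2, rt
Reagents that add atoms: tert-butyldimethylsilyl chloride, SMILES CC(C)(C)[Si](C)(C)Cl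
Why: Routine silylation of a phenol, which gives a fluoride-labile group that tolerates Grignard formation.

Step 10
Reactants: 14 (4-bromo-2-methoxyphenoxy)(tert-butyl)dimethylsilane; 12 anomeric sulfone
Product: 17 (2S,3S,4S,5S)-2-[4-(tert-butyldimethylsilyloxy)-3-methoxyphenyl]-3-[(tert-butyldimethylsilyloxy)methyl]-4-[(tert-butyldiphenylsilyloxy)methyl]-5-[3-methoxy-4-(tosyloxy)phenyl]tetrahydrofuran, via arylmagnesium bromide 15 (not isolated), via arylzinc bromide 16 (not isolated)
Conditions: aryl bromide, Mg, I2 (cat.), THF, rt to 45 °C; ZnBr2 (1.1 equiv per Grignard), THF, rt; then the sulfone, THF, 0 °C to rt; arylzinc in threefold excess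
Reagents that add atoms: none
Why: The zinc and magnesium halides ionise the sulfone to the ring oxocarbenium ion, which the arylzinc captures (substitution of 2-benzenesulfonyl cyclic ethers by organozinc reagents). In the envelope with both arms pseudoequatorial the nucleophile should enter on the inside face, syn to the adjacent arm and anti to the other arm and the existing aryl group, which is the sense the inside-attack model for five-membered oxocarbenium ions predicts and sets the new benzylic centre cis to its arm. The mild Lewis acid and the sulfonyloxy aryl group should preserve the first benzylic centre.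

Step 11
Reactants: 17 fully protected tetrahydrofuran
Product: 19 eduesmine [(2S,3S,4S,5S)-2,5-bis(4-hydroxy-3-methoxyphenyl)tetrahydrofuran-3,4-diyl]dimethanol, via desilylated monotosylate 18 (not isolated)
Conditions: Bu4NF (5 equiv), THF, rt; then aq. KOH, MeOH, 60 °C; aq. NH4Cl
Reagents that add atoms: none
Why: Fluoride cleaves the three silyl ethers and hydroxide then attacks sulfur of the aryl sulfonate to release the second phenol; neither acid nor hydrogen is used, so the benzylic ether carbons should keep their configuration.

## Compound list

1 | vanillin (4-hydroxy-3-methoxybenzaldehyde) | COc1cc(C=O)ccc1O | starting material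
2 | 3-methoxy-4-(tosyloxy)benzaldehyde (vanillin tosylate) | COc1cc(C=O)ccc1OS(=O)(=O)c1ccc(C)cc1 | intermediate
3 | (Z)-but-2-ene-1,4-diol | OC/C=C\CO | starting material
4 | (Z)-4-(tert-butyldiphenylsilyloxy)but-2-en-1-ol | OC/C=C\CO[Si](c1ccccc1)(c1ccccc1)C(C)(C)C | intermediate
5 | (Z)-4-(tert-butyldiphenylsilyloxy)but-2-enal | O=C/C=C\CO[Si](c1ccccc1)(c1ccccc1)C(C)(C)C | intermediate
6 | (E)-4-(tert-butyldiphenylsilyloxy)but-2-enal | O=C/C=C/CO[Si](c1ccccc1)(c1ccccc1)C(C)(C)C | intermediate
7 | (4S,5S)-4-[(tert-butyldiphenylsilyloxy)methyl]-5-[3-methoxy-4-(tosyloxy)phenyl]dihydrofuran-2(3H)-one | COc1cc(ccc1OS(=O)(=O)c1ccc(C)cc1)[C@H]1OC(=O)C[C@H]1CO[Si](c1ccccc1)(c1ccccc1)C(C)(C)C | intermediate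
8 | lithium enolate of lactone 7 | COc1cc(ccc1OS(=O)(=O)c1ccc(C)cc1)[C@H]1OC(O[Li])=C[C@H]1CO[Si](c1ccccc1)(c1ccccc1)C(C)(C)C | intermediate
9 | (3S,4S,5S)-3-(hydroxymethyl)-4-[(tert-butyldiphenylsilyloxy)methyl]-5-[3-methoxy-4-(tosyloxy)phenyl]dihydrofuran-2(3H)-one | COc1cc(ccc1OS(=O)(=O)c1ccc(C)cc1)[C@H]1OC(=O)[C@H](CO)[C@H]1CO[Si](c1ccccc1)(c1ccccc1)C(C)(C)C | intermediate
10 | (3S,4S,5S)-3-[(tert-butyldimethylsilyloxy)methyl]-4-[(tert-butyldiphenylsilyloxy)methyl]-5-[3-methoxy-4-(tosyloxy)phenyl]dihydrofuran-2(3H)-one | COc1cc(ccc1OS(=O)(=O)c1ccc(C)cc1)[C@H]1OC(=O)[C@H](CO[Si](C)(C)C(C)(C)C)[C@H]1CO[Si](c1ccccc1)(c1ccccc1)C(C)(C)C | intermediate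
11 | (3S,4S,5S)-3-[(tert-butyldimethylsilyloxy)methyl]-4-[(tert-butyldiphenylsilyloxy)methyl]-5-[3-methoxy-4-(tosyloxy)phenyl]tetrahydrofuran-2-ol, both C2 epimers | COc1cc(ccc1OS(=O)(=O)c1ccc(C)cc1)[C@H]1OC(O)[C@H](CO[Si](C)(C)C(C)(C)C)[C@H]1CO[Si](c1ccccc1)(c1ccccc1)C(C)(C)C | intermediate
12 | (3S,4S,5S)-2-(benzenesulfonyl)-3-[(tert-butyldimethylsilyloxy)methyl]-4-[(tert-butyldiphenylsilyloxy)methyl]-5-[3-methoxy-4-(tosyloxy)phenyl]tetrahydrofuran, both C2 epimers | COc1cc(ccc1OS(=O)(=O)c1ccc(C)cc1)[C@H]1OC(S(=O)(=O)c2ccccc2)[C@H](CO[Si](C)(C)C(C)(C)C)[C@H]1CO[Si](c1ccccc1)(c1ccccc1)C(C)(C)C | intermediate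
13 | 4-bromo-2-methoxyphenol | COc1cc(Br)ccc1O | starting material
14 | (4-bromo-2-methoxyphenoxy)(tert-butyl)dimethylsilane | COc1cc(Br)ccc1O[Si](C)(C)C(C)(C)C | intermediate
15 | [4-(tert-butyldimethylsilyloxy)-3-methoxyphenyl]magnesium bromide | COc1cc([Mg]Br)ccc1O[Si](C)(C)C(C)(C)C | intermediate
16 | [4-(tert-butyldimethylsilyloxy)-3-methoxyphenyl]zinc bromide | COc1cc([Zn]Br)ccc1O[Si](C)(C)C(C)(C)C | intermediate
17 | (2S,3S,4S,5S)-2-[4-(tert-butyldimethylsilyloxy)-3-methoxyphenyl]-3-[(tert-butyldimethylsilyloxy)methyl]-4-[(tert-butyldiphenylsilyloxy)methyl]-5-[3-methoxy-4-(tosyloxy)phenyl]tetrahydrofuran | COc1cc(ccc1OS(=O)(=O)c1ccc(C)cc1)[C@H]1O[C@H](c2ccc(O[Si](C)(C)C(C)(C)C)c(OC)c2)[C@H](CO[Si](C)(C)C(C)(C)C)[C@H]1CO[Si](c1ccccc1)(c1ccccc1)C(C)(C)C | intermediate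
18 | 4-[(2S,3S,4S,5S)-5-(4-hydroxy-3-methoxyphenyl)-3,4-bis(hydroxymethyl)tetrahydrofuran-2-yl]-2-methoxyphenyl 4-methylbenzenesulfonate | COc1cc(ccc1OS(=O)(=O)c1ccc(C)cc1)[C@H]1O[C@H](c2ccc(O)c(OC)c2)[C@H](CO)[C@H]1CO | intermediate
19 | eduesmine, [(2S,3S,4S,5S)-2,5-bis(4-hydroxy-3-methoxyphenyl)tetrahydrofuran-3,4-diyl]dimethanol | COc1cc([C@H]2O[C@H](c3ccc(O)c(OC)c3)[C@H](CO)[C@H]2CO)ccc1O | target

## Step count and risks

Total: 11 steps. Longest linear sequence: 9 steps (steps 2, 3, 4, 5, 6, 7, 8, 10, 11, from diol 3).

**Step 4 (key step).** Three processes may defeat it. Self-annulation of the enal or acyl-anion coupling may outrun the cross-annulation. The extended enaminol may expel the γ-silyloxy group and drain into a redox isomerisation. Enantio- and cis-selectivity may be insufficient, since induction by chiral triazolium carbenes with simple aryl aldehydes is less developed than with activated ketones. The fallback sets out from 2 and returns at 7 by an auxiliary-controlled anti-aldol route. The imide methyl 4-[(4S)-4-benzyl-2-oxooxazolidin-3-yl]-4-oxobutanoate F1 (from (S)-4-benzyloxazolidin-2-one and methyl 4-chloro-4-oxobutanoate) would react with 2 under MgCl2 (cat.), Et3N and Me3SiCl in EtOAc; the chelated Z-enolate should react on the face away from the benzyl group to give the silylated anti-aldol adduct F2. CF3CO2H in CH2Cl2–MeOH would then remove the silyl group and close the ring to the cis-lactone imide F3, NaBH4 in THF–H2O would reduce the imide to the hydroxymethyl lactone F4 with release of the auxiliary, and TBDPSCl with imidazole would give 7.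

**Step 10.** Facial selectivity at the ring cation may be poor or opposite to the inside-attack expectation. Proton loss to the dihydrofuran, or ionisation at the other benzylic carbon, may also intervene. The fallback uses the stereocomplementary order of events, because aryl and hydride would enter on the same face. It sets out from lactone 10 and returns at 17. The aryllithium F5 (from 14 and n-BuLi, THF, −78 °C) adds to the lactone carbonyl to give the hemiketal F6, which is reduced with Et3SiH and BF3·OEt2 in CH2Cl2 at −78 °C. If hydride proved to enter anti to the adjacent arm, this sequence would give 17.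

**Step 5.** Formaldehyde may polymerise before it reacts, a second hydroxymethylation may occur, or retro-aldol or dehydration may take place on warming. The fallback sets out from 7 and returns at 9. Enolate 8 is alkylated with benzyl chloromethyl ether to the benzyloxymethyl lactone F7, and the benzyl ether is cleaved with BCl3 and pentamethylbenzene in CH2Cl2 at −78 °C. This stage has no electron-rich benzylic ether to ionise.

**Step 11.** Hot hydroxide on the free phenolate may cause partial loss of configuration at the benzylic ether carbons through reversible quinone-methide ring opening, or sulfonate cleavage may be incomplete. The fallback changes the cleavage from nucleophilic attack at sulfur to single-electron reduction. It sets out from 17 and returns at 19: the sequence is stopped after the Bu4NF stage, 18 is isolated, and Mg in MeOH at rt converts 18 to 19 without hot hydroxide; no new compound arises.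

## Further compounds

F1 | step 4 | methyl 4-[(4S)-4-benzyl-2-oxooxazolidin-3-yl]-4-oxobutanoate | COC(=O)CCC(=O)N1[C@@H](Cc2ccccc2)COC1=O
F2 | step 4 | methyl (3R,4S)-3-{[(4S)-4-benzyl-2-oxooxazolidin-3-yl]carbonyl}-4-[3-methoxy-4-(tosyloxy)phenyl]-4-(trimethylsilyloxy)butanoate | COC(=O)C[C@H]([C@H](O[Si](C)(C)C)c1ccc(OS(=O)(=O)c2ccc(C)cc2)c(OC)c1)C(=O)N1[C@@H](Cc2ccccc2)COC1=O
F3 | step 4 | (4S)-4-benzyl-3-{[(2S,3R)-2-[3-methoxy-4-(tosyloxy)phenyl]-5-oxotetrahydrofuran-3-yl]carbonyl}oxazolidin-2-one | COc1cc(ccc1OS(=O)(=O)c1ccc(C)cc1)[C@H]1OC(=O)C[C@H]1C(=O)N1[C@@H](Cc2ccccc2)COC1=O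
F4 | step 4 | (4S,5S)-4-(hydroxymethyl)-5-[3-methoxy-4-(tosyloxy)phenyl]dihydrofuran-2(3H)-one | COc1cc(ccc1OS(=O)(=O)c1ccc(C)cc1)[C@H]1OC(=O)C[C@H]1CO
F5 | step 10 | [4-(tert-butyldimethylsilyloxy)-3-methoxyphenyl]lithium | COc1cc([Li])ccc1O[Si](C)(C)C(C)(C)C
F6 | step 10 | (3S,4S,5S)-2-[4-(tert-butyldimethylsilyloxy)-3-methoxyphenyl]-3-[(tert-butyldimethylsilyloxy)methyl]-4-[(tert-butyldiphenylsilyloxy)methyl]-5-[3-methoxy-4-(tosyloxy)phenyl]tetrahydrofuran-2-ol | COc1cc(ccc1OS(=O)(=O)c1ccc(C)cc1)[C@H]1OC(O)(c2ccc(O[Si](C)(C)C(C)(C)C)c(OC)c2)[C@H](CO[Si](C)(C)C(C)(C)C)[C@H]1CO[Si](c1ccccc1)(c1ccccc1)C(C)(C)C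
F7 | step 5 | (3S,4S,5S)-3-[(benzyloxy)methyl]-4-[(tert-butyldiphenylsilyloxy)methyl]-5-[3-methoxy-4-(tosyloxy)phenyl]dihydrofuran-2(3H)-one | COc1cc(ccc1OS(=O)(=O)c1ccc(C)cc1)[C@H]1OC(=O)[C@H](COCc2ccccc2)[C@H]1CO[Si](c1ccccc1)(c1ccccc1)C(C)(C)C
F0 | step 11 | none | none
A1 | alternative 1 | 5-(d-menthyloxy)furan-2(5H)-one, single acetal epimer | O=C1O[C@H](O[C@H]2C[C@@H](C)CC[C@@H]2C(C)C)C=C1
A2 | alternative 1 | 2-[4-(benzyloxy)-3-methoxyphenyl]-1,3-dithiane | COc1cc(C2SCCCS2)ccc1OCc1ccccc1
A3 | alternative 1 | 4-(benzyloxy)-3-methoxybenzaldehyde | COc1cc(C=O)ccc1OCc1ccccc1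
A4 | alternative 1 | 3-{[4-(benzyloxy)-3-methoxyphenyl](hydroxy)methyl}-4-{2-[4-(benzyloxy)-3-methoxyphenyl]-1,3-dithian-2-yl}-5-(d-menthyloxy)dihydrofuran-2(3H)-one, all ring substituents trans | O=C1O[C@H](O[C@H]2C[C@@H](C)CC[C@@H]2C(C)C)[C@@H](C3(SCCCS3)c4ccc(OCc5ccccc5)c(OC)c4)[C@@H]1[C@H](O)c6ccc(OCc7ccccc7)c(OC)c6
A5 | alternative 2 | (3R,4R)-N,N'-di(quinolin-8-yl)tetrahydrofuran-3,4-dicarboxamide (trans) | C1OC[C@H](C(=O)Nc2cccc3cccnc23)[C@H]1C(=O)Nc1cccc2cccnc12
A6 | alternative 2 | 1-(benzyloxy)-4-iodo-2-methoxybenzene | COc1cc(I)ccc1OCc1ccccc1
A7 | alternative 2 | 2,5-bis[4-(benzyloxy)-3-methoxyphenyl]-N,N'-di(quinolin-8-yl)tetrahydrofuran-3,4-dicarboxamide, each aryl cis to the adjacent amide | COc1cc(ccc1OCc1ccccc1)[C@H]2O[C@H](c3ccc(OCc4ccccc4)c(OC)c3)[C@H](C(=O)Nc5cccc6cccnc56)[C@H]2C(=O)Nc7cccc8cccnc78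
A8 | alternative 3 | 1-(benzyloxy)-4-(diazomethyl)-2-methoxybenzene | COc1cc(C=[N+]=[N-])ccc1OCc1ccccc1
A9 | alternative 3 | dimethyl fumarate | COC(=O)/C=C/C(=O)OC
A10 | alternative 3 | dimethyl all-trans-2,5-bis[4-(benzyloxy)-3-methoxyphenyl]tetrahydrofuran-3,4-dicarboxylate | COc1cc(ccc1OCc1ccccc1)[C@@H]2O[C@@H](c3ccc(OCc4ccccc4)c(OC)c3)[C@H](C(=O)OC)[C@H]2C(=O)OC
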